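Ask of each flask how old its J is at the end.

| flask | Z | X | E | temperature | remark | time |
|---|---|---|---|---|---|---|
| amber | 0.25 M | 0.325 M | 1.9 mM | 35 °C | run made earlier |  |
| ochre | 0.25 M | 0.325 M | 0.95 mM | 50 °C | run made earlier |  |
| blue | 0.25 M | 0.325 M | 1.4 mM | 35 °C | run made earlier |  |
| cedar | 0.25 M | 0.325 M | 1.9 mM | 50 °C | everything together at the start | 12 h |
| ash | 0.25 M | 0.325 M (fed, over 5.0 h) | 1.9 mM |  | the addition at 10 °C, then warmed to 50 °C; the feed brings no volume worth counting | 12 h |
| oak | 0.25 M (fed, over 5.0 h) | 0.325 M | 1.9 mM | 50 °C | all else is in the flask from the start; the feed brings no volume worth counting | 12 h |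
| maple | 0.25 M | 0.325 M (fed, over 5.0 h) | 1.9 mM | 50 °C | all else is in the flask from the start; the feed brings no volume worth counting | 12 h |

- amber (time / h: J / %, Q / %): 4.00: 1.0, 0; 8.00: 0.8, 0; 10.0: 1.0, 0; 15.0: 2.7, 0
- ochre (time / h: J / %, Q / %): 1.00: 0, 0.3; 2.50: 0, 0; 6.00: 0.6, 0; 15.0: 5.1, 2.5
- blue (time / h: J / %, Q / %): 4.00: 0, 0; 10.0: 0, 0; 20.0: 2.9, 0; 30.0: 3.6, 0.7

(scatter of a reading: 0.5 percentage points)

* the flask with the highest share of J in J plus Q ("all alike" if they lie within 1.5 percentage points) (cedar / ash / oak / maple / all alike)
* share of J in J plus Q at the end, cedar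
* share of J in J plus Q at the end, ash
* share of J in J plus Q at the end, oak
* share of J in J plus Q at the end, maple

- candidate steps: Z + E -> E + D; X + E + D -> E + J; J -> Q

Two chemists read these runs differently. The second holds that Q comes from J by one first-order step whatever the recipe, so the four flasks should read alike, near the share of J that ochre showed at 15.0 h, 67.1%. The first holds that a feed changes when J is born, and that younger J has had less time to turn into Q.

My own reckoning follows the first. Treat Q as a correction to J: the lost share, Q over J plus Q (the complement of the selectivity), is about a rate times the mean age of J. D piles up from Z like the level in a tank, and J is drawn from it in proportion to that level, so early on the flow into J is a ramp from zero, and I take it as one throughout. The mean age of what arrives on a ramp is a third of the ramp's length.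

Ochre lost 32.9% at a mean age of 5.00 h, so J loses 0.0658 h⁻¹, the ageing rate: the share lost per hour of mean age at 50 °C. It is read from one pair of readings, each with a scatter of 0.5 percentage points.

Cedar's ramp gives a mean age of 4.00 h and a share of 73.7%. Ash stays cold through its feed, and I start its ramp at the warming: 2.33 h and 84.6%. In oak, Z arrives on average half a feed late, which gives 3.17 h and 79.2%. In maple, the rising X thins the earliest J, which gives 3.66 h and 75.9%.

The forecast takes the first chemist's side with a rate of 0.1 per hour, and its shares differ from mine, cedar's being lower: cedar 70%, ash 80%, oak 74%, maple 72%, highest ash. For ash it argues that “nearly nothing happens at 10 °C, so there are effectively 7 h at 50 °C”.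

The simulation gives cedar 74.3%, ash 84.4%, oak 78.7%, maple 76.4%, so ash stands highest, and the forecast holds.

    Z + E → E + D (k = 63.0 M⁻¹ h⁻¹, Ea = 74.0 kJ mol⁻¹)
    X + E + D → E + J (k = 43.0 M⁻² h⁻¹, Ea = 59.0 kJ mol⁻¹)
    J → Q (k = 0.0680 h⁻¹, Ea = 103 kJ mol⁻¹)
    (constants at 50 °C)

Cedar holds more J at the end than ash, 9.46% against 4.76%. Carried to cedar read at 30 h, the ageing rate on a ramp gives a lost share of 65.8%, and that flask lost 55.7%, so there the correction overshoots. The second chemist's view has its region when cedar and ash are left to 120 h, where the two differ by less than the margin: cedar 4.58%, ash 5.01%.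

The data were computed for an exercise, noise included.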